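**Retrosynthetic overview**
- Ring A is bought as (R)-carvone 1. Its stereocentre directs the alkylation that creates the quaternary C-5 and is then excised by ozonolytic hydrodealkenylation.
- Ring B is the key ring: an endo Diels–Alder reaction of the resulting 6,6-disubstituted 1-vinylcyclohexene with an (E)-α,β-dimethyl enal sets C-1 and C-2. An acid shift then moves the alkene into the ring fusion.
- The arylmethyl group comes from an aryllithium adding to the C-1 aldehyde, followed by radical deoxygenation.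
- The side chain is cut at its CH2–CH= bond: a ring-bound alkyl Grignard is coupled with an (E)-vinyl iodide that carries the diol. That fragment comes from a bought (S)-hydroxy lactone by chelation-controlled methyl addition and carboalumination.
- Ring order: ring A (bought) → ring B (cycloaddition) → arene → side chain → aryl sulfates last.

Assumption: the target is isolated as its disodium salt and is listed, like the task structure, as the neutral bis(hydrogen sulfate); locants are those of the octahydronaphthalene core (C-1 methyl/arylmethyl, C-2 methyl, C-5 methyl/side chain, C-4a=C-8a alkene).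

**Route**

Step 1
Reactants: 1 (R)-carvone
Product: 3 ethyl 2-[(1R,4R)-1-methyl-2-oxo-4-(prop-1-en-2-yl)cyclohexyl]acetate, via lithium enolate 2 (not isolated)
Conditions: LiBH(s-Bu)3, THF, −78 °C; then BrCH2CO2Et, DMPU, −78 → 0 °C
Reagents that add atoms: ethyl bromoacetate CCOC(=O)CBr
Why: Conjugate hydride reduction gives the regiodefined enolate, and its alkylation by axial (chair-like) attack with the isopropenyl group equatorial puts the acetate arm cis to isopropenyl, so the new quaternary carbon (future C-5) is R (about 5:1 expected, minor epimer removed by chromatography).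

Step 2
Reactants: 3 ethyl 2-[(1R,4R)-1-methyl-2-oxo-4-(prop-1-en-2-yl)cyclohexyl]acetate
Product: 5 ethyl 2-[(1R)-1-methyl-2-oxocyclohexyl]acetate, via methoxy hydroperoxide 4 (not isolated)
Conditions: O3, MeOH, −78 °C; then FeSO4·7H2O, PhSH, −78 → 25 °C
Reagents that add atoms: none
Why: Ozonolysis of the only C=C gives the α-methoxy hydroperoxide, divalent iron reduces it to an alkoxy radical that loses methyl acetate by β-scission, and the ring radical takes H from thiophenol (hydrodealkenylation), turning the spent carvone stereocentre into CH2 without touching the quaternary centre.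

Step 3
Reactants: 5 ethyl 2-[(1R)-1-methyl-2-oxocyclohexyl]acetate
Product: 7 ethyl 2-[(1R)-1-methyl-2-(trifluoromethanesulfonyloxy)cyclohex-2-en-1-yl]acetate, via potassium enolate 6 (not isolated)
Conditions: KN(SiMe3)2, THF, −78 °C; then PhNTf2, −78 → 0 °C
Reagents that add atoms: N-phenylbis(trifluoromethanesulfonimide) FC(F)(F)S(=O)(=O)N(c1ccccc1)S(=O)(=O)C(F)(F)F
Why: Kinetic enolisation can only occur at the single α-CH2 of the ketone (the other α-carbon is quaternary, the ester α-H is less acidic) and O-triflation gives the enol triflate; no stereocentre is touched.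

Step 4
Reactants: 7 ethyl 2-[(1R)-1-methyl-2-(trifluoromethanesulfonyloxy)cyclohex-2-en-1-yl]acetate
Product: 8 ethyl 2-[(1R)-2-ethenyl-1-methylcyclohex-2-en-1-yl]acetate
Conditions: CH2=CHSnBu3, Pd(PPh3)4 (5 mol%), LiCl, THF, 65 °C
Reagents that add atoms: tributyl(vinyl)stannane C=C[Sn](CCCC)(CCCC)CCCC
Why: Stille cross-coupling of the enol triflate (zerovalent palladium, LiCl-assisted) gives the 1,3-diene with the ring double bond fixed next to the quaternary carbon; no stereocentre is touched.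

Step 5
Reactants: 8 ethyl 2-[(1R)-2-ethenyl-1-methylcyclohex-2-en-1-yl]acetate
Product: 9 2-[(1R)-2-ethenyl-1-methylcyclohex-2-en-1-yl]ethan-1-ol
Conditions: LiAlH4, Et2O, 0 °C
Reagents that add atoms: none
Why: Hydride reduction of the ester gives the primary alcohol and leaves the diene untouched.

Step 6
Reactants: 9 2-[(1R)-2-ethenyl-1-methylcyclohex-2-en-1-yl]ethan-1-ol
Product: 10 (6R)-6-(2-chloroethyl)-1-ethenyl-6-methylcyclohex-1-ene
Conditions: PPh3, CCl4, 50 °C
Reagents that add atoms: tetrachloromethane ClC(Cl)(Cl)Cl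
Why: Appel chlorination (SN2 at the primary carbinol) installs a chloride that is inert to the Lewis acid, the aryllithium and the tin hydride used next, yet can later be turned into a Grignard reagent.

Step 7
Reactants: 10 (6R)-6-(2-chloroethyl)-1-ethenyl-6-methylcyclohex-1-ene; 11 (E)-2-methylbut-2-enal (tiglic aldehyde)
Product: 12 (1R,2S,5R,8aS)-5-(2-chloroethyl)-1,2,5-trimethyl-1,2,3,5,6,7,8,8a-octahydronaphthalene-1-carbaldehyde
Conditions: EtAlCl2 (0.5 equiv), CH2Cl2, −78 → −40 °C
Reagents that add atoms: none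
Why: The Lewis-acid-promoted Diels–Alder cycloaddition forms ring B with "ortho" regiochemistry (the formyl-bearing carbon bonds to the ring terminus C-8a), through the endo transition state (formyl under the diene, both methyls exo) and on the diene face anti to the pseudoaxial chloroethyl arm at C-5, so the E-enal gives the cis C-1/C-2 methyls and C-5 fixes their absolute sense as 1R,2S (about 4:1 facial selectivity expected by analogy with related 6,6-disubstituted vinylcyclohexenes, minor isomer separated).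

Step 8
Reactants: 12 (1R,2S,5R,8aS)-5-(2-chloroethyl)-1,2,5-trimethyl-1,2,3,5,6,7,8,8a-octahydronaphthalene-1-carbaldehyde
Product: 13 (1R,2S,5R)-5-(2-chloroethyl)-1,2,5-trimethyl-1,2,3,4,5,6,7,8-octahydronaphthalene-1-carbaldehyde
Conditions: TsOH·H2O (0.2 equiv), benzene, 80 °C
Reagents that add atoms: none
Why: Acid-catalysed alkene isomerisation through the tertiary C-4a cation moves the double bond to the thermodynamically favoured tetrasubstituted C-4a=C-8a position, erasing the C-8a centre, while the quaternary C-1 and C-5 and the remote C-2 cannot epimerise.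

Step 9
Reactants: 14 hydroquinone
Product: 15 1,4-bis(methoxymethoxy)benzene
Conditions: NaH, DMF, 0 °C; then MOMCl, 0 → 25 °C
Reagents that add atoms: chloromethyl methyl ether COCCl
Why: Williamson etherification masks both phenols as MOM ethers, which later direct ortho-lithiation and are removed by mild acid.

Step 10
Reactants: 13 (1R,2S,5R)-5-(2-chloroethyl)-1,2,5-trimethyl-1,2,3,4,5,6,7,8-octahydronaphthalene-1-carbaldehyde; 15 1,4-bis(methoxymethoxy)benzene
Product: 19 O-{[2,5-bis(methoxymethoxy)phenyl][(1R,2S,5R)-5-(2-chloroethyl)-1,2,5-trimethyl-1,2,3,4,5,6,7,8-octahydronaphthalen-1-yl]methyl} S-methyl carbonodithioate (carbinol epimers), via aryllithium 16 (not isolated), via lithium alkoxide 17 (not isolated), via lithium xanthate 18 (not isolated)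
Conditions: 15, n-BuLi, THF, 0 °C; then 13, −78 → −20 °C; then CS2, 0 °C; then MeI, 0 → 25 °C
Reagents that add atoms: carbon disulfide S=C=S; iodomethane CI
Why: Directed ortho-lithiation gives the aryllithium, which adds 1,2 to the neopentyl aldehyde, and the alkoxide is trapped in the same flask with CS2 and MeI as the S-methyl xanthate (the new carbinol centre forms as a mixture and is removed in the next step).

Step 11
Reactants: 19 the S-methyl xanthate
Product: 20 2-{[(1R,2S,5R)-5-(2-chloroethyl)-1,2,5-trimethyl-1,2,3,4,5,6,7,8-octahydronaphthalen-1-yl]methyl}-1,4-bis(methoxymethoxy)benzene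
Conditions: Bu3SnH, AIBN, toluene, 90 °C
Reagents that add atoms: none
Why: Barton–McCombie radical deoxygenation through a stabilised benzylic radical gives the ArCH2 group without cationic intermediates (no Wagner–Meerwein shift or Friedel–Crafts closure onto the alkene), and the primary chloride survives.

Step 12
Reactants: 21 5-bromo-2-methylpent-2-ene; 22 (S)-3-hydroxyoxolan-2-one [(S)-α-hydroxy-γ-butyrolactone]
Product: 24 (3S)-1,3-dihydroxy-8-methylnon-7-en-4-one (in equilibrium with its cyclic hemiketal), via homoprenyllithium 23 (not isolated)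
Conditions: 21, Li (1% Na), Et2O, −15 °C; then 22 (0.45 equiv), THF, −78 °C; aq. NH4Cl
Reagents that add atoms: none
Why: The first equivalent of organolithium deprotonates the hydroxyl and the second adds once to the lactone carbonyl (the chelated tetrahedral lithium lactolate does not collapse at −78 °C), giving the α-hydroxy ketone after work-up with the bought (S) centre intact.

Step 13
Reactants: 24 (3S)-1,3-dihydroxy-8-methylnon-7-en-4-one
Product: 25 (3S,4R)-4,8-dimethylnon-7-ene-1,3,4-triol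
Conditions: MeMgBr (4 equiv), THF, −78 → 0 °C
Reagents that add atoms: methylmagnesium bromide C[Mg]Br
Why: In this Cram-chelate-controlled Grignard addition magnesium bridges the ketone oxygen and the α-alkoxide, methyl adds from the face of the α-hydrogen, and the tertiary carbinol forms as R, giving the (3S,4R) anti-diol (≥10:1 expected).

Step 14
Reactants: 25 (3S,4R)-4,8-dimethylnon-7-ene-1,3,4-triol
Product: 26 2-[(4S,5R)-2,2,5-trimethyl-5-(4-methylpent-3-en-1-yl)-1,3-dioxolan-4-yl]ethan-1-ol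
Conditions: Me2C(OMe)2, PPTS (cat.), acetone, 25 °C
Reagents that add atoms: 2,2-dimethoxypropane COC(C)(C)OC
Why: Acid-catalysed transketalisation gives the thermodynamically preferred five-membered acetonide of the vicinal diol and leaves the primary alcohol free.

Step 15
Reactants: 26 2-[(4S,5R)-2,2,5-trimethyl-5-(4-methylpent-3-en-1-yl)-1,3-dioxolan-4-yl]ethan-1-ol
Product: 27 (4S,5R)-4-(2-iodoethyl)-2,2,5-trimethyl-5-(4-methylpent-3-en-1-yl)-1,3-dioxolane
Conditions: I2, PPh3, imidazole, CH2Cl2, 0 °C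
Reagents that add atoms: iodine II
Why: Appel-type iodination converts the primary alcohol into the iodide by SN2.

Step 16
Reactants: 27 (4S,5R)-4-(2-iodoethyl)-2,2,5-trimethyl-5-(4-methylpent-3-en-1-yl)-1,3-dioxolane
Product: 28 (4S,5R)-4-(but-3-yn-1-yl)-2,2,5-trimethyl-5-(4-methylpent-3-en-1-yl)-1,3-dioxolane
Conditions: LiC≡CH·H2NCH2CH2NH2, DMSO, 25 °C
Reagents that add atoms: lithium acetylide–ethylenediamine complex [Li]C#C.NCCN
Why: SN2 alkylation of lithium acetylide by the primary iodide gives the terminal alkyne, the acetonide preventing the tertiary oxygen from closing onto the iodide.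

Step 17
Reactants: 28 (4S,5R)-4-(but-3-yn-1-yl)-2,2,5-trimethyl-5-(4-methylpent-3-en-1-yl)-1,3-dioxolane
Product: 30 (4S,5R)-4-[(3E)-4-iodo-3-methylbut-3-en-1-yl]-2,2,5-trimethyl-5-(4-methylpent-3-en-1-yl)-1,3-dioxolane, via alkenylalane 29 (not isolated)
Conditions: Me3Al, Cp2ZrCl2 (0.25 equiv), CH2Cl2, 0 → 25 °C; then I2, THF, −30 °C
Reagents that add atoms: trimethylaluminium C[Al](C)C; iodine II
Why: Negishi zirconium-catalysed carboalumination adds Me–Al syn across the alkyne with methyl on the internal carbon, and iodinolysis with retention gives the (E)-trisubstituted vinyl iodide.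

Step 18
Reactants: 20 2-{[(1R,2S,5R)-5-(2-chloroethyl)-1,2,5-trimethyl-1,2,3,4,5,6,7,8-octahydronaphthalen-1-yl]methyl}-1,4-bis(methoxymethoxy)benzene; 30 the (E)-vinyl iodide
Product: 32 (4S,5R)-4-[(3E)-6-{(1R,5R,6S)-5-[2,5-bis(methoxymethoxy)benzyl]-1,5,6-trimethyl-1,2,3,4,5,6,7,8-octahydronaphthalen-1-yl}-3-methylhex-3-en-1-yl]-2,2,5-trimethyl-5-(4-methylpent-3-en-1-yl)-1,3-dioxolane, via Grignard reagent 31 (not isolated)
Conditions: 20, Mg (I2-activated), THF, 60 °C; then 30, PdCl2(dppf) (5 mol%), THF, 0 → 25 °C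
Reagents that add atoms: none
Why: Magnesium insertion into the primary chloride followed by Kumada–Corriu sp3–sp2 coupling forms the CH2–CH= bond with retention of the E geometry; no stereocentre is involved.

Step 19
Reactants: 32 the coupled bis-MOM ether acetonide
Product: 33 2-{[(1R,2S,5R)-5-[(3E,7S,8R)-7,8-dihydroxy-4,8,12-trimethyltrideca-3,11-dien-1-yl]-1,2,5-trimethyl-1,2,3,4,5,6,7,8-octahydronaphthalen-1-yl]methyl}benzene-1,4-diol
Conditions: HCl (2 M aq.), MeOH–THF, degassed, 25 → 40 °C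
Reagents that add atoms: none
Why: Mild acetal hydrolysis cleaves both MOM ethers and the acetonide without protonating the hindered alkenes, and exclusion of air protects the hydroquinone.

Step 20
Reactants: 33 the hydroquinone diol
Product: 35 2-{[(1R,2S,5R)-5-[(3E,7S,8R)-7,8-dihydroxy-4,8,12-trimethyltrideca-3,11-dien-1-yl]-1,2,5-trimethyl-1,2,3,4,5,6,7,8-octahydronaphthalen-1-yl]methyl}-1,4-phenylene bis(hydrogen sulfate), via disodium bisphenoxide 34 (not isolated)
Conditions: NaH (2.05 equiv), DMF, 0 °C, Ar; then SO3·NMe3 (2.5 equiv), 0 → 25 °C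
Reagents that add atoms: sulfur trioxide–trimethylamine complex C[N+](C)(C)S(=O)(=O)[O-]
Why: Only the phenols are deprotonated by two equivalents of NaH, and the phenoxides react with SO3·NMe3 far faster than the neutral hindered secondary and tertiary alcohols, so O-sulfation is confined to the hydroquinone oxygens and no stereocentre is affected.

**Compound list**

1 | (R)-carvone, (5R)-2-methyl-5-(prop-1-en-2-yl)cyclohex-2-en-1-one | O=C1C(C)=CC[C@@H](C(C)=C)C1 | starting material
2 | lithium (5R)-2-methyl-5-(prop-1-en-2-yl)cyclohex-1-en-1-olate | [Li]OC1=C(C)CC[C@@H](C(C)=C)C1 | intermediate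
3 | ethyl 2-[(1R,4R)-1-methyl-2-oxo-4-(prop-1-en-2-yl)cyclohexyl]acetate | CCOC(=O)C[C@@]1(C)CC[C@H](CC1=O)C(C)=C | intermediate
4 | ethyl 2-[(1R,4R)-4-(1-hydroperoxy-1-methoxyethyl)-1-methyl-2-oxocyclohexyl]acetate (epimers at the peroxy carbon) | CCOC(=O)C[C@@]1(C)CC[C@H](CC1=O)C(C)(OC)OO | intermediate
5 | ethyl 2-[(1R)-1-methyl-2-oxocyclohexyl]acetate | CCOC(=O)C[C@@]1(C)CCCCC1=O | intermediate
6 | potassium (6R)-6-(2-ethoxy-2-oxoethyl)-6-methylcyclohex-1-en-1-olate | CCOC(=O)C[C@@]1(C)CCCC=C1O[K] | intermediate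
7 | ethyl 2-[(1R)-1-methyl-2-(trifluoromethanesulfonyloxy)cyclohex-2-en-1-yl]acetate | CCOC(=O)C[C@@]1(C)CCCC=C1OS(=O)(=O)C(F)(F)F | intermediate
8 | ethyl 2-[(1R)-2-ethenyl-1-methylcyclohex-2-en-1-yl]acetate | CCOC(=O)C[C@@]1(C)CCCC=C1C=C | intermediate
9 | 2-[(1R)-2-ethenyl-1-methylcyclohex-2-en-1-yl]ethan-1-ol | OCC[C@@]1(C)CCCC=C1C=C | intermediate
10 | (6R)-6-(2-chloroethyl)-1-ethenyl-6-methylcyclohex-1-ene | ClCC[C@@]1(C)CCCC=C1C=C | intermediate
11 | (E)-2-methylbut-2-enal (tiglic aldehyde) | C/C=C(\C)C=O | starting material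
12 | (1R,2S,5R,8aS)-5-(2-chloroethyl)-1,2,5-trimethyl-1,2,3,5,6,7,8,8a-octahydronaphthalene-1-carbaldehyde | ClCC[C@@]1(C)CCC[C@H]2C1=CC[C@H](C)[C@@]2(C)C=O | intermediate
13 | (1R,2S,5R)-5-(2-chloroethyl)-1,2,5-trimethyl-1,2,3,4,5,6,7,8-octahydronaphthalene-1-carbaldehyde | ClCC[C@@]1(C)CCCC2=C1CC[C@H](C)[C@@]2(C)C=O | intermediate
14 | hydroquinone (benzene-1,4-diol) | Oc1ccc(O)cc1 | starting material
15 | 1,4-bis(methoxymethoxy)benzene | COCOc1ccc(OCOC)cc1 | intermediate
16 | [2,5-bis(methoxymethoxy)phenyl]lithium | [Li]c1cc(OCOC)ccc1OCOC | intermediate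
17 | lithium alkoxide from addition of 16 to 13 (carbinol epimers) | ClCC[C@@]1(C)CCCC2=C1CC[C@H](C)[C@@]2(C)C(O[Li])c1cc(OCOC)ccc1OCOC | intermediate
18 | lithium O-alkyl dithiocarbonate of 17 (carbinol epimers) | ClCC[C@@]1(C)CCCC2=C1CC[C@H](C)[C@@]2(C)C(OC(=S)S[Li])c1cc(OCOC)ccc1OCOC | intermediate
19 | O-{[2,5-bis(methoxymethoxy)phenyl][(1R,2S,5R)-5-(2-chloroethyl)-1,2,5-trimethyl-1,2,3,4,5,6,7,8-octahydronaphthalen-1-yl]methyl} S-methyl carbonodithioate (carbinol epimers) | ClCC[C@@]1(C)CCCC2=C1CC[C@H](C)[C@@]2(C)C(OC(=S)SC)c1cc(OCOC)ccc1OCOC | intermediate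
20 | 2-{[(1R,2S,5R)-5-(2-chloroethyl)-1,2,5-trimethyl-1,2,3,4,5,6,7,8-octahydronaphthalen-1-yl]methyl}-1,4-bis(methoxymethoxy)benzene | ClCC[C@@]1(C)CCCC2=C1CC[C@H](C)[C@@]2(C)Cc1cc(OCOC)ccc1OCOC | intermediate
21 | 5-bromo-2-methylpent-2-ene | CC(C)=CCCBr | starting material
22 | (S)-3-hydroxyoxolan-2-one | O=C1OCC[C@@H]1O | starting material
23 | (4-methylpent-3-en-1-yl)lithium | CC(C)=CCC[Li] | intermediate
24 | (3S)-1,3-dihydroxy-8-methylnon-7-en-4-one | CC(C)=CCCC(=O)[C@@H](O)CCO | intermediate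
25 | (3S,4R)-4,8-dimethylnon-7-ene-1,3,4-triol | CC(C)=CCC[C@@](C)(O)[C@@H](O)CCO | intermediate
26 | 2-[(4S,5R)-2,2,5-trimethyl-5-(4-methylpent-3-en-1-yl)-1,3-dioxolan-4-yl]ethan-1-ol | CC(C)=CCC[C@@]1(C)OC(C)(C)O[C@H]1CCO | intermediate
27 | (4S,5R)-4-(2-iodoethyl)-2,2,5-trimethyl-5-(4-methylpent-3-en-1-yl)-1,3-dioxolane | CC(C)=CCC[C@@]1(C)OC(C)(C)O[C@H]1CCI | intermediate
28 | (4S,5R)-4-(but-3-yn-1-yl)-2,2,5-trimethyl-5-(4-methylpent-3-en-1-yl)-1,3-dioxolane | CC(C)=CCC[C@@]1(C)OC(C)(C)O[C@H]1CCC#C | intermediate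
29 | (E)-alkenyl(dimethyl)alane from 28 (AlMe2 on the terminal carbon, methyl on the internal carbon) | CC(C)=CCC[C@@]1(C)OC(C)(C)O[C@H]1CC/C(C)=C/[Al](C)C | intermediate
30 | (4S,5R)-4-[(3E)-4-iodo-3-methylbut-3-en-1-yl]-2,2,5-trimethyl-5-(4-methylpent-3-en-1-yl)-1,3-dioxolane | CC(C)=CCC[C@@]1(C)OC(C)(C)O[C@H]1CC/C(C)=C/I | intermediate
31 | Grignard reagent of 20 (CH2CH2MgCl in place of CH2CH2Cl) | Cl[Mg]CC[C@@]1(C)CCCC2=C1CC[C@H](C)[C@@]2(C)Cc1cc(OCOC)ccc1OCOC | intermediate
32 | (4S,5R)-4-[(3E)-6-{(1R,5R,6S)-5-[2,5-bis(methoxymethoxy)benzyl]-1,5,6-trimethyl-1,2,3,4,5,6,7,8-octahydronaphthalen-1-yl}-3-methylhex-3-en-1-yl]-2,2,5-trimethyl-5-(4-methylpent-3-en-1-yl)-1,3-dioxolane | CC(C)=CCC[C@@]1(C)OC(C)(C)O[C@H]1CC/C(C)=C/CC[C@@]1(C)CCCC2=C1CC[C@H](C)[C@@]2(C)Cc1cc(OCOC)ccc1OCOC | intermediate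
33 | 2-{[(1R,2S,5R)-5-[(3E,7S,8R)-7,8-dihydroxy-4,8,12-trimethyltrideca-3,11-dien-1-yl]-1,2,5-trimethyl-1,2,3,4,5,6,7,8-octahydronaphthalen-1-yl]methyl}benzene-1,4-diol | CC(C)=CCC[C@@](C)(O)[C@@H](O)CC/C(C)=C/CC[C@@]1(C)CCCC2=C1CC[C@H](C)[C@@]2(C)Cc1cc(O)ccc1O | intermediate
34 | disodium bisphenoxide of 33 | CC(C)=CCC[C@@](C)(O)[C@@H](O)CC/C(C)=C/CC[C@@]1(C)CCCC2=C1CC[C@H](C)[C@@]2(C)Cc1cc(O[Na])ccc1O[Na] | intermediate
35 | 2-{[(1R,2S,5R)-5-[(3E,7S,8R)-7,8-dihydroxy-4,8,12-trimethyltrideca-3,11-dien-1-yl]-1,2,5-trimethyl-1,2,3,4,5,6,7,8-octahydronaphthalen-1-yl]methyl}-1,4-phenylene bis(hydrogen sulfate) | CC(C)=CCC[C@@](C)(O)[C@@H](O)CC/C(C)=C/CC[C@@]1(C)CCCC2=C1CC[C@H](C)[C@@]2(C)Cc1cc(OS(=O)(=O)O)ccc1OS(=O)(=O)O | target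

**Step count and risks**

Total: 20 steps. Longest linear sequence: 13 steps from (R)-carvone (steps 1–8, 10, 11, 18, 19, 20). Side branches: step 9 (arene) and steps 12–17 (diol fragment).

The three steps most likely to fail:

Step 7 (Diels–Alder). A hindered diene meets a trisubstituted enal, and the facial preference rests only on methyl versus chloroethyl at C-5. The fallback sets out from diene 10 and aldehyde 11 and comes back at 12. Aldehyde 11 is first converted (ethylene glycol, TsOH, benzene, Dean–Stark) into 2-[(2E)-but-2-en-2-yl]-1,3-dioxolane F1. Diene 10 and this acetal are then joined in a cationic dioxolenium Diels–Alder reaction (TMSOTf, CH2Cl2, −90 °C), which is far more reactive and runs colder, giving the dioxolane-protected cycloadduct F2. Aqueous TsOH in acetone frees aldehyde 12.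

Step 8 (acid isomerisation). The C-4a cation could undergo a 1,2-shift from C-5 or a Prins-type closure with the aldehyde instead of simple proton loss. The fallback sets out from 12 and comes back at 20. Aldehyde 12 is carried with its C-4=C-4a double bond through the aryllithium 16 addition and one-flask xanthate formation, passing the lithium alkoxide of the 4,4a-ene series F3 and the lithium xanthate of the 4,4a-ene series F4 to the S-methyl xanthate of the 4,4a-ene series F5. Bu3SnH/AIBN then gives the deoxygenated 4,4a-ene F6. The alkene is moved last by radical hydrogen-atom-transfer isomerisation with chloro[N,N'-bis(3,5-di-tert-butylsalicylidene)ethane-1,2-diaminato]cobalt (achiral, trivalent cobalt, 5 mol%) and PhSiH3 (cat.) in benzene at 25 °C, conditions under which the electron-rich arene cannot close onto a cation; this gives 20.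

Step 20 (chemoselective sulfation). The secondary alcohol may be sulfated as well, or the hydroquinone dianion may oxidise. The fallback sets out from 33 and comes back at 35. The vicinal diol is masked with PhB(OH)2 (pyridine, 4 Å sieves) as the cyclic phenylboronate of 33 F7. Both phenols are sulfated with SO3·pyridine to the cyclic phenylboronate of 35 F8. The boron is then removed oxidatively (NaBO3·4H2O, aqueous THF, pH 8), which aryl sulfates tolerate, to give 35.

**Further compounds**

F1 | step 7 | 2-[(2E)-but-2-en-2-yl]-1,3-dioxolane | C/C=C(\C)C1OCCO1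
F2 | step 7 | 2-[(1R,2S,5R,8aS)-5-(2-chloroethyl)-1,2,5-trimethyl-1,2,3,5,6,7,8,8a-octahydronaphthalen-1-yl]-1,3-dioxolane | ClCC[C@@]1(C)CCC[C@H]2C1=CC[C@H](C)[C@@]2(C)C1OCCO1
F3 | step 8 | 4,4a-ene isomer of 17 (8a-H cis to the C-1 methyl; carbinol epimers) | ClCC[C@@]1(C)CCC[C@H]2C1=CC[C@H](C)[C@@]2(C)C(O[Li])c1cc(OCOC)ccc1OCOC
F4 | step 8 | 4,4a-ene isomer of 18 (8a-H cis to the C-1 methyl; carbinol epimers) | ClCC[C@@]1(C)CCC[C@H]2C1=CC[C@H](C)[C@@]2(C)C(OC(=S)S[Li])c1cc(OCOC)ccc1OCOC
F5 | step 8 | 4,4a-ene isomer of 19 (8a-H cis to the C-1 methyl; carbinol epimers) | ClCC[C@@]1(C)CCC[C@H]2C1=CC[C@H](C)[C@@]2(C)C(OC(=S)SC)c1cc(OCOC)ccc1OCOC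
F6 | step 8 | 4,4a-ene isomer of 20 (8a-H cis to the C-1 methyl) | ClCC[C@@]1(C)CCC[C@H]2C1=CC[C@H](C)[C@@]2(C)Cc1cc(OCOC)ccc1OCOC
F7 | step 20 | cyclic phenylboronate of 33 (boron on the two diol oxygens) | CC(C)=CCC[C@@]1(C)OB(c2ccccc2)O[C@H]1CC/C(C)=C/CC[C@@]1(C)CCCC2=C1CC[C@H](C)[C@@]2(C)Cc1cc(O)ccc1O
F8 | step 20 | cyclic phenylboronate of 35 (boron on the two diol oxygens) | CC(C)=CCC[C@@]1(C)OB(c2ccccc2)O[C@H]1CC/C(C)=C/CC[C@@]1(C)CCCC2=C1CC[C@H](C)[C@@]2(C)Cc1cc(OS(=O)(=O)O)ccc1OS(=O)(=O)O
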